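The ring of the target, a 4-hydroxycyclopent-2-enone made of C8–C12 with the C9 ketone, the C10=C11 alkene and the tertiary carbinol C12, is a constitutional isomer of a 2,5-disubstituted furylcarbinol; the route rests on breaking C8–C12 back to that furan. A chiral Brønsted acid catalysed Piancatelli rearrangement then closes the five-membered ring, forms C8–C12 and sets C12 in one operation. Its precursor is a racemic furyl propargyl carbinol: the furan supplies C9–C12 and carries the (Z)-octenyl chain on its other α-carbon, the carbinol carbon is C8, and the alkyne C6≡C7 with the ester chain later becomes the 5E,7E-dienone by isomerization alone. C10 is chlorinated last.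

Key step: step 5

Remark: positions are given in prostanoid numbering (C1 ester carbon, ring C8–C12, chain C13–C20); by the CIP rules the target is 12S; the sense of induction of the chiral acid in step 5 cannot be predicted with confidence, so whichever enantiomer favours the 12S series is to be used.

Step 1
Reactants: 1 furan; 2 1-bromooct-2-yne
Product: 4 2-(oct-2-yn-1-yl)furan, via 2-furyllithium 3 (not isolated)
Conditions: 1 (1.3 equiv), n-BuLi (1.15 equiv), THF, 0 °C; then 2 (1.0 equiv), −78 °C → rt
Reagents that add atoms: none
Why: α-Lithiation of furan followed by SN2 alkylation of the 2-furyllithium at the primary propargylic bromide, the low addition temperature limiting SN2′ attack and deprotonation of the doubly activated CH2 of the product.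

Step 2
Reactants: 4 2-(oct-2-yn-1-yl)furan
Product: 5 2-[(Z)-oct-2-en-1-yl]furan
Conditions: H2 (1 atm), Lindlar catalyst (Pd/CaCO3, Pb-poisoned), quinoline, hexane, rt
Reagents that add atoms: none
Why: Lindlar semihydrogenation delivers both hydrogens to one face of the alkyne on the poisoned palladium surface, which should give the Z-alkene (C14=C15) without reducing the furan.

Step 3
Reactants: 5 2-[(Z)-oct-2-en-1-yl]furan
Product: 7 5-[(Z)-oct-2-en-1-yl]furan-2-carbaldehyde, via iminium chloride 6 (not isolated)
Conditions: POCl3 (1.2 equiv), DMF, 0 °C → rt; then H2O, aq NaOH to pH 8, 0 °C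
Reagents that add atoms: N,N-dimethylformamide, CN(C)C=O (formyl carbon); water, O (carbonyl oxygen, on hydrolysis of 6)
Why: Vilsmeier–Haack formylation, in which the chloroiminium ion substitutes the electron-rich 2-alkylfuran at its free α-position while the isolated Z-alkene is inert, and hydrolysis of the iminium salt releases the aldehyde (C8).

Step 4
Reactants: 7 5-[(Z)-oct-2-en-1-yl]furan-2-carbaldehyde; 8 methyl hept-6-ynoate
Product: 10 methyl 8-hydroxy-8-{5-[(Z)-oct-2-en-1-yl]furan-2-yl}oct-6-ynoate (racemic carbinol), via methylzinc acetylide 9 (not isolated)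
Conditions: 8 (1.5 equiv), Me2Zn (1.5 equiv), N-methylimidazole (10 mol %), toluene, 0 °C → rt; then 7, rt; sat. aq NH4Cl
Reagents that add atoms: none
Why: Dimethylzinc-mediated alkynylation (1,2-addition of an alkynylzinc to the aldehyde), chosen because the organozinc leaves the methyl ester untouched; the carbinol forms as a racemate, which is irrelevant because this centre is ionized in step 5.

Step 5
Reactants: 10 methyl 8-hydroxy-8-{5-[(Z)-oct-2-en-1-yl]furan-2-yl}oct-6-ynoate
Product: 11 methyl 7-[(1R,2S)-2-hydroxy-2-[(Z)-oct-2-en-1-yl]-5-oxocyclopent-3-en-1-yl]hept-6-ynoate (8R,12S; hydroxyl trans to the alkynyl chain)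
Conditions: TRIP-derived N-triflylphosphoramide [3,3′-bis(2,4,6-triisopropylphenyl)-BINOL N-triflyl phosphoramide] (10 mol %, its enantiomer chosen for the 12S alcohol), H2O (5 equiv), toluene, 30 °C
Reagents that add atoms: water, O
Why: Proposed new method: the chiral acid ionizes the furyl propargyl carbinol to a furfuryl cation held as an ion pair with the phosphoramide anion, water adds at the octenyl-bearing furan α-carbon (the future C12), the cyclic hemiketal opens to a dihydroxypentadienyl cation C12–C11–C10–C9–C8, and this cation cyclizes before the resulting oxyallyl cation collapses to the C9 ketone with the C10=C11 alkene. The closest known reactions are the achiral acid-mediated Piancatelli rearrangement of 5-alkyl-2-furylcarbinols to 4-alkyl-4-hydroxycyclopentenones and the chiral phosphoric acid catalysed aza-Piancatelli and Nazarov reactions, in which a chiral anion likewise steers a cationic 4π closure; new here is the combination of water as nucleophile, a fully substituted carbinol terminus and anion control. The single ring formed, the cyclopentenone C8–C12, is closed by C8–C12 bond formation in a thermal conrotatory 4π electrocyclization of the pentadienyl cation. C12 is set by the catalyst, whose anion hydrogen-bonds to the C9 and C12 hydroxyls of the cation, fixes its helical twist and so the direction of conrotation, while C8 follows from the conrotatory motion of the cation with hydroxyl and alkynyl groups outside (trans) and does not matter because step 6 erases it. The step needs water to attack the substituted furan carbon rather than the alkyne terminus (Meyer–Schuster path) or the carbinol carbon: return at the carbinol carbon only regenerates 10, the furan oxocarbenium carbon carries more of the charge than the alkyne terminus, and only the ring-opened cation is drained irreversibly by cyclization. It also needs a tight ion pair, which the nonpolar solvent, the small measured amount of water and the two hydroxyl anchors of the substrate-derived cation should provide.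

Step 6
Reactants: 11 methyl 7-[(1R,2S)-2-hydroxy-2-[(Z)-oct-2-en-1-yl]-5-oxocyclopent-3-en-1-yl]hept-6-ynoate
Product: 13 methyl (5E,7E)-7-[(2S)-2-hydroxy-2-[(Z)-oct-2-en-1-yl]-5-oxocyclopent-3-en-1-ylidene]hept-5-enoate, via allenone 12 (not isolated)
Conditions: Et3N (10 mol %), toluene, 0 °C → rt; then PPh3 (20 mol %), PhOH (20 mol %), rt
Reagents that add atoms: none
Why: Amine-mediated propargyl-to-allenyl prototropy of the β,γ-alkynyl ketone (C8–H is α to C9 and propargylic) followed by phosphine-catalysed allenone-to-dienone isomerization (PPh3 adds at C7 and phenol relays a proton from C5 to C7), which under reversible, thermodynamic control should give the 5E,7E-dienone; C8 becomes sp2 and C12 is untouched, since the weak amine forms no alkoxide and so opens no retro-aldol path.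

Step 7
Reactants: 13 methyl (5E,7E)-7-[(2S)-2-hydroxy-2-[(Z)-oct-2-en-1-yl]-5-oxocyclopent-3-en-1-ylidene]hept-5-enoate
Product: 14 methyl (5E,7E)-7-[(2S)-4-chloro-2-hydroxy-2-[(Z)-oct-2-en-1-yl]-5-oxocyclopent-3-en-1-ylidene]hept-5-enoate (target)
Conditions: PhICl2 (1.1 equiv), pyridine (3 equiv), CH2Cl2, 0 °C, dark
Reagents that add atoms: iodobenzene dichloride, ClI(Cl)c1ccccc1
Why: α-Chlorination of an enone with iodobenzene dichloride and pyridine by addition, chlorination and elimination: a nucleophile (chloride or pyridine) adds at C11, the C9 enolate is chlorinated at C10 and loss of HX restores C10=C11, a sequence only the ring enone can complete because C10 alone carries an α-hydrogen, while the isolated Z-alkene should be spared by one equivalent of the pyridine-moderated reagent at 0 °C in the dark.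

Compound list
1 | furan | c1ccoc1 | starting material
2 | 1-bromooct-2-yne | CCCCCC#CCBr | starting material
3 | 2-furyllithium | [Li]c1ccco1 | intermediate
4 | 2-(oct-2-yn-1-yl)furan | CCCCCC#CCc1ccco1 | intermediate
5 | 2-[(Z)-oct-2-en-1-yl]furan | CCCCC/C=C\Cc1ccco1 | intermediate
6 | N,N-dimethyl-1-{5-[(Z)-oct-2-en-1-yl]furan-2-yl}methaniminium chloride | CCCCC/C=C\Cc1ccc(o1)C=[N+](C)C.[Cl-] | intermediate
7 | 5-[(Z)-oct-2-en-1-yl]furan-2-carbaldehyde | CCCCC/C=C\Cc1ccc(o1)C=O | intermediate
8 | methyl hept-6-ynoate | C#CCCCCC(=O)OC | starting material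
9 | (7-methoxy-7-oxohept-1-yn-1-yl)(methyl)zinc, the methylzinc acetylide of 8 | C[Zn]C#CCCCCC(=O)OC | intermediate
10 | methyl 8-hydroxy-8-{5-[(Z)-oct-2-en-1-yl]furan-2-yl}oct-6-ynoate, racemic at the carbinol carbon | CCCCC/C=C\Cc1ccc(o1)C(O)C#CCCCCC(=O)OC | intermediate
11 | methyl 7-[(1R,2S)-2-hydroxy-2-[(Z)-oct-2-en-1-yl]-5-oxocyclopent-3-en-1-yl]hept-6-ynoate (8R,12S) | CCCCC/C=C\C[C@]1(O)C=CC(=O)[C@@H]1C#CCCCCC(=O)OC | intermediate
12 | methyl 7-[(2S)-2-hydroxy-2-[(Z)-oct-2-en-1-yl]-5-oxocyclopent-3-en-1-ylidene]hept-6-enoate (allenone C8=C7=C6, allene axis undefined) | CCCCC/C=C\C[C@]1(O)C=CC(=O)C1=C=CCCCCC(=O)OC | intermediate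
13 | methyl (5E,7E)-7-[(2S)-2-hydroxy-2-[(Z)-oct-2-en-1-yl]-5-oxocyclopent-3-en-1-ylidene]hept-5-enoate (12S) | CCCCC/C=C\C[C@]1(O)C=CC(=O)/C1=C/C=C/CCCC(=O)OC | intermediate
14 | methyl (5E,7E)-7-[(2S)-4-chloro-2-hydroxy-2-[(Z)-oct-2-en-1-yl]-5-oxocyclopent-3-en-1-ylidene]hept-5-enoate (12S, 14Z) | CCCCC/C=C\C[C@]1(O)C=C(Cl)C(=O)/C1=C/C=C/CCCC(=O)OC | target

Total step count: 7. Longest linear sequence: 7 steps (furan 1 to target 14); methyl hept-6-ynoate 8 enters as a purchased fragment in step 4.

Steps most likely to fail

Step 5 (proposed new method). The chiral anion may not control the sense of conrotation well enough, so that enantioselectivity is low. Ionization by the chiral acid may also be too slow to outrun decomposition of the electron-rich furan. The fallback uses known chemistry and sets out from 10. An achiral Lewis acid (Dy(OTf)3, 10 mol %, t-BuOH/H2O 5:1, 80 °C, or ZnCl2 in aqueous acetone) should promote the ordinary Piancatelli rearrangement to racemic methyl 7-[trans-2-hydroxy-2-[(Z)-oct-2-en-1-yl]-5-oxocyclopent-3-en-1-yl]hept-6-ynoate F1. This is isomerized under the conditions of step 6 to racemic methyl (5E,7E)-7-[2-hydroxy-2-[(Z)-oct-2-en-1-yl]-5-oxocyclopent-3-en-1-ylidene]hept-5-enoate F2. The enantiomers of F2 are then separated by preparative HPLC or SFC on a polysaccharide chiral stationary phase. The 12S enantiomer is 13, where the route is rejoined.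

Step 7. Electrophilic chlorine may add across the isolated C14=C15 alkene, or the nucleophile may engage the exocyclic dienone rather than C11, eroding chemoselectivity. The fallback sets out from 13 and uses a nucleophilic oxidant that ignores unactivated alkenes. Epoxidation of the ring enone (30% H2O2, cat. NaOH, MeOH, −20 °C) should give the 10,11-epoxy ketone, methyl (5E,7E)-7-[3,4-epoxy-2-hydroxy-2-[(Z)-oct-2-en-1-yl]-5-oxocyclopentylidene]hept-5-enoate F3. Treatment with HCl (conc. aq HCl, THF, 0 °C → rt) should open the epoxide at C10, the α-keto carbon remote from the quaternary C12. The resulting chlorohydrin, methyl (5E,7E)-7-[4-chloro-3-hydroxy-2-hydroxy-2-[(Z)-oct-2-en-1-yl]-5-oxocyclopentylidene]hept-5-enoate F4, dehydrates in the same flask to 14, where the route is rejoined.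

Step 6. The hydrogen relay may stall at the allenone. The phosphine or the tertiary hydroxyl may add to the electrophilic allenone or dienone. The exocyclic C7=C8 bond may settle as an E/Z mixture. The fallback sets out from 11 and separates the two prototropic shifts, replacing nucleophilic catalysis by metal hydride catalysis. Et3N (10 mol %, CH2Cl2, 0 °C) alone gives the allenone 12, which is isolated. A palladium hydride catalyst (Pd2(dba)3·CHCl3 2.5 mol %, PPh3 10 mol %, AcOH 10 mol %, toluene, 50 °C) then moves the hydrogen by hydropalladation of the allene to a π-allyl complex and β-hydride elimination. This should give the conjugated 5E,7E-dienone 13, where the route is rejoined. No compound outside the list is made.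

Further compounds
F1 | step 5 | racemic methyl 7-[trans-2-hydroxy-2-[(Z)-oct-2-en-1-yl]-5-oxocyclopent-3-en-1-yl]hept-6-ynoate (11 and its mirror image) | CCCCC/C=C\C[C@]1(O)C=CC(=O)[C@@H]1C#CCCCCC(=O)OC.CCCCC/C=C\C[C@@]1(O)C=CC(=O)[C@H]1C#CCCCCC(=O)OC
F2 | step 5 | racemic methyl (5E,7E)-7-[2-hydroxy-2-[(Z)-oct-2-en-1-yl]-5-oxocyclopent-3-en-1-ylidene]hept-5-enoate (13 and its mirror image) | CCCCC/C=C\C[C@]1(O)C=CC(=O)/C1=C/C=C/CCCC(=O)OC.CCCCC/C=C\C[C@@]1(O)C=CC(=O)/C1=C/C=C/CCCC(=O)OC
F3 | step 7 | methyl (5E,7E)-7-[3,4-epoxy-2-hydroxy-2-[(Z)-oct-2-en-1-yl]-5-oxocyclopentylidene]hept-5-enoate (10,11-epoxide of 13, carbinol carbon as in 13, epoxide configuration undefined) | CCCCC/C=C\C[C@]1(O)C2OC2C(=O)/C1=C/C=C/CCCC(=O)OC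
F4 | step 7 | methyl (5E,7E)-7-[4-chloro-3-hydroxy-2-hydroxy-2-[(Z)-oct-2-en-1-yl]-5-oxocyclopentylidene]hept-5-enoate (10-chloro-11-hydroxy ketone, carbinol carbon as in 13, C10 and C11 undefined) | CCCCC/C=C\C[C@]1(O)C(O)C(Cl)C(=O)/C1=C/C=C/CCCC(=O)OC
F0 | step 6 | none | none
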